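## Retrosynthetic overview

1. Last bond made is C5'–C6' of the lactone (side chain numbered C1' = ArOCH2, C2'/C3' = epoxide, C5' = lactone CH–O, C8' = lactone C=O). Alcohol 8 and allylic carbonate 9 are joined by a redox-neutral iridium-catalysed coupling. The carbonate CH2, normally an electrophile, becomes a nucleophilic β-carbanion of the acrylate (homoenolate-type d3 synthon) and attacks the aldehyde carbon generated in situ from 8. The catalyst sets C5' and the hydroxy ester lactonises.
2. C7–O–C1' aryl ether: Mitsunobu coupling of hydrangetin 6 with epoxy alcohol 5.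
3. Epoxide: Sharpless epoxidation of E-allylic alcohol 4 sets C2' and C3' together.
4. E-trisubstituted alkene: Negishi methylalumination and hydroxymethylation of alkyne 1.
5. Ring order: coumarin bought intact, then the oxirane (step 2), then the α-methylene-γ-butyrolactone last (step 5).

Assumption: 1, 6 and 9 are bought as catalogue compounds.

## Route

Step 1
Reactants: 1 tert-butyl(but-3-yn-1-yloxy)dimethylsilane
Product: 4 (2E)-5-{[tert-butyl(dimethyl)silyl]oxy}-3-methylpent-2-en-1-ol, via alkenylalane 2 (not isolated), via lithium alanate 3 (not isolated)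
Conditions: AlMe3 (2.5 equiv), Cp2ZrCl2 (0.25 equiv), CH2Cl2, 0 °C to rt; excess AlMe3 evaporated; n-BuLi, THF, −78 °C; (CH2O)n, −78 °C to rt; aq. potassium sodium tartrate
Reagents that add atoms: trimethylaluminium C[Al](C)C; formaldehyde (from paraformaldehyde) C=O
Why: Negishi zirconium-catalysed methylalumination adds Me and Al syn across the terminal alkyne with Al on the terminal carbon, so the E geometry is fixed before the alanate is trapped by formaldehyde with retention (carbometalation then hydroxymethylation).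

Step 2
Reactants: 4 (2E)-5-{[tert-butyl(dimethyl)silyl]oxy}-3-methylpent-2-en-1-ol
Product: 5 [(2R,3R)-3-(2-{[tert-butyl(dimethyl)silyl]oxy}ethyl)-3-methyloxiran-2-yl]methanol
Conditions: Ti(OiPr)4 (10 mol%), D-(−)-diethyl tartrate (12 mol%), t-BuOOH (2 equiv, decane), 4 Å MS, CH2Cl2, −20 °C
Reagents that add atoms: tert-butyl hydroperoxide CC(C)(C)OO
Why: Sharpless asymmetric epoxidation, in which the allylic hydroxyl binds the titanium tartrate complex and D-(−)-diethyl tartrate directs oxygen to the face that gives the (2R,3R)-epoxide of an E-3,3-disubstituted allylic alcohol (the geraniol pattern, typically above 90% ee), creating both epoxide stereocentres at once.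

Step 3
Reactants: 5 [(2R,3R)-3-(2-{[tert-butyl(dimethyl)silyl]oxy}ethyl)-3-methyloxiran-2-yl]methanol; 6 7-hydroxy-8-methoxy-2H-chromen-2-one (hydrangetin)
Product: 7 7-{[(2R,3R)-3-(2-{[tert-butyl(dimethyl)silyl]oxy}ethyl)-3-methyloxiran-2-yl]methoxy}-8-methoxy-2H-chromen-2-one
Conditions: PPh3, DIAD, THF, 0 °C to rt
Reagents that add atoms: none
Why: Mitsunobu etherification, in which the acidic 7-OH of the coumarin (pKa about 8) displaces the activated primary oxyphosphonium at C1', a carbon that is not stereogenic, so both epoxide stereocentres are untouched.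

Step 4
Reactants: 7 7-{[(2R,3R)-3-(2-{[tert-butyl(dimethyl)silyl]oxy}ethyl)-3-methyloxiran-2-yl]methoxy}-8-methoxy-2H-chromen-2-one
Product: 8 7-{[(2R,3R)-3-(2-hydroxyethyl)-3-methyloxiran-2-yl]methoxy}-8-methoxy-2H-chromen-2-one
Conditions: Bu4NF, AcOH (1:1), THF, 0 °C to rt
Reagents that add atoms: none
Why: Fluoride-mediated desilylation driven by Si–F bond formation, buffered with acetic acid so that neither the epoxide nor the coumarin lactone is attacked; no stereocentre is involved.

Step 5
Reactants: 8 7-{[(2R,3R)-3-(2-hydroxyethyl)-3-methyloxiran-2-yl]methoxy}-8-methoxy-2H-chromen-2-one; 9 methyl 2-{[(tert-butoxycarbonyl)oxy]methyl}prop-2-enoate (2 equiv)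
Product: 12 8-methoxy-7-{[(2R,3R)-3-methyl-3-{[(2S)-4-methylidene-5-oxooxolan-2-yl]methyl}oxiran-2-yl]methoxy}-2H-chromen-2-one (CNP0318299.1), via epoxy aldehyde 10 (not isolated), via hydroxy ester 11 (not isolated)
Conditions: [Ir(cod)Cl]2 (2.5 mol%), (S)-SEGPHOS (5 mol%), 4-chloro-3-nitrobenzoic acid (10 mol%), Cs2CO3 (20 mol%), THF, 60 °C
Reagents that add atoms: none
Why: Iridium-catalysed transfer-hydrogenative carbonyl 2-(alkoxycarbonyl)allylation (Krische-type redox-triggered allylation): the cyclometalated iridium benzoate dehydrogenates 8 to aldehyde 10 and uses those two hydrogens to reduce carbonate 9 (losing CO2 and t-BuOH) to a nucleophilic 2-(methoxycarbonyl)allyl iridium, which adds through a closed chair transition state to the Si face of 10 under control of (S)-SEGPHOS to set 5'S before the alkoxide closes onto the ester; because 10 is consumed as it forms, as with the β-alkoxy and α-stereogenic aldehydes this reaction class carries without elimination or epimerisation, the base-labile β,γ-epoxy aldehyde should not accumulate (the ligand antipode gives the 5'-epimer, and the facial sense is assigned from my recollection of this catalyst family, so it is confirmed on a model alcohol first).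

## Compound list

1 | tert-butyl(but-3-yn-1-yloxy)dimethylsilane | C#CCCO[Si](C)(C)C(C)(C)C | starting material
2 | [(1E)-4-{[tert-butyl(dimethyl)silyl]oxy}-2-methylbut-1-en-1-yl]dimethylaluminium | C[Al](C)/C=C(\C)CCO[Si](C)(C)C(C)(C)C | intermediate
3 | lithium butyl[(1E)-4-{[tert-butyl(dimethyl)silyl]oxy}-2-methylbut-1-en-1-yl]dimethylaluminate | [Li+].CCCC[Al-](C)(C)/C=C(\C)CCO[Si](C)(C)C(C)(C)C | intermediate
4 | (2E)-5-{[tert-butyl(dimethyl)silyl]oxy}-3-methylpent-2-en-1-ol | OC/C=C(\C)CCO[Si](C)(C)C(C)(C)C | intermediate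
5 | [(2R,3R)-3-(2-{[tert-butyl(dimethyl)silyl]oxy}ethyl)-3-methyloxiran-2-yl]methanol | CC(C)(C)[Si](C)(C)OCC[C@@]1(C)O[C@@H]1CO | intermediate
6 | 7-hydroxy-8-methoxy-2H-chromen-2-one (hydrangetin) | Oc1ccc2ccc(=O)oc2c1OC | starting material
7 | 7-{[(2R,3R)-3-(2-{[tert-butyl(dimethyl)silyl]oxy}ethyl)-3-methyloxiran-2-yl]methoxy}-8-methoxy-2H-chromen-2-one | CC(C)(C)[Si](C)(C)OCC[C@@]1(C)O[C@@H]1COc1ccc2ccc(=O)oc2c1OC | intermediate
8 | 7-{[(2R,3R)-3-(2-hydroxyethyl)-3-methyloxiran-2-yl]methoxy}-8-methoxy-2H-chromen-2-one | OCC[C@@]1(C)O[C@@H]1COc1ccc2ccc(=O)oc2c1OC | intermediate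
9 | methyl 2-{[(tert-butoxycarbonyl)oxy]methyl}prop-2-enoate | C=C(COC(=O)OC(C)(C)C)C(=O)OC | starting material
10 | 2-[(2R,3R)-3-{[(8-methoxy-2-oxo-2H-chromen-7-yl)oxy]methyl}-2-methyloxiran-2-yl]acetaldehyde | O=CC[C@@]1(C)O[C@@H]1COc1ccc2ccc(=O)oc2c1OC | intermediate
11 | methyl (4S)-4-hydroxy-5-[(2R,3R)-3-{[(8-methoxy-2-oxo-2H-chromen-7-yl)oxy]methyl}-2-methyloxiran-2-yl]-2-methylidenepentanoate | C=C(C[C@@H](C[C@@]1(C)O[C@@H]1COc1ccc2ccc(=O)oc2c1OC)O)C(=O)OC | intermediate
12 | 8-methoxy-7-{[(2R,3R)-3-methyl-3-{[(2S)-4-methylidene-5-oxooxolan-2-yl]methyl}oxiran-2-yl]methoxy}-2H-chromen-2-one | C=C1C[C@@H](C[C@@]2(C)O[C@@H]2COc2ccc3ccc(=O)oc3c2OC)OC1=O | target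

## Step count and risks

Total steps: 5. Longest linear sequence: 5 steps (1 → 4 → 5 → 7 → 8 → 12).

**Step 5 (highest risk).** The transient β,γ-epoxy aldehyde 10 could open to a γ-hydroxy enal under base, alcohol 8 could be O-allylated by 9, and catalyst control next to the epoxide is untested. The fallback sets out from 4 and comes back at 12; it introduces the epoxide last, so the iridium step runs on an epoxide-free alcohol. Mitsunobu coupling of 4 with 6 (PPh3, DIAD, THF) gives the allyl aryl ether 7-{[(2E)-5-{[tert-butyl(dimethyl)silyl]oxy}-3-methylpent-2-en-1-yl]oxy}-8-methoxy-2H-chromen-2-one F1. Bu4NF/AcOH then frees the homoallylic alcohol 7-{[(2E)-5-hydroxy-3-methylpent-2-en-1-yl]oxy}-8-methoxy-2H-chromen-2-one F2. The same iridium-catalysed coupling with 9 passes through the aldehyde (3E)-5-[(8-methoxy-2-oxo-2H-chromen-7-yl)oxy]-3-methylpent-3-enal F3 and the hydroxy ester methyl (4R,6E)-4-hydroxy-8-[(8-methoxy-2-oxo-2H-chromen-7-yl)oxy]-6-methyl-2-methylideneoct-6-enoate F4 to the alkenyl lactone 8-methoxy-7-{[(2E)-3-methyl-4-[(2R)-4-methylidene-5-oxooxolan-2-yl]but-2-en-1-yl]oxy}-2H-chromen-2-one F5. The descriptor at the carbinol carbon reads R in F4 and F5 only because the CIP ranking changes without the epoxide; the spatial arrangement is that of 12. Shi epoxidation (D-fructose-derived ketone, KHSO5 as Oxone, K2CO3 buffer, MeCN/dimethoxymethane/water, 0 °C) then oxidises only the electron-rich trisubstituted alkene, from the face that gives the (2R,3R)-epoxide, to give 12.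

**Step 3.** The Mitsunobu reaction of a 2,3-epoxy alcohol with an ortho-methoxy phenol may stall or give hydrazide alkylation. The fallback sets out from 5 and comes back at 7; it replaces the redox condensation by a sulfonate alkylation. Treatment of 5 with 4-nitrobenzenesulfonyl chloride (Et3N, cat. DMAP, CH2Cl2, 0 °C) gives the nosylate [(2R,3R)-3-(2-{[tert-butyl(dimethyl)silyl]oxy}ethyl)-3-methyloxiran-2-yl]methyl 4-nitrobenzenesulfonate F6. SN2 displacement at its primary carbon by the phenoxide of 6 (Cs2CO3, DMF, rt) gives 7.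

**Step 1.** The one-pot carboalumination and alanate hydroxymethylation can suffer from protodealumination, incomplete trapping or silyl ether loss. The fallback sets out from 1 and comes back at 4; it builds the alkene by carbonyl olefination instead of carbometalation. Gold-catalysed Markovnikov hydration of 1 (Ph3PAuCl/AgOTf cat., dioxane/water, 60 °C) gives the ketone 4-{[tert-butyl(dimethyl)silyl]oxy}butan-2-one F7. Horner–Wadsworth–Emmons olefination (triethyl phosphonoacetate, NaH, THF) gives the enoate ethyl (2E)-5-{[tert-butyl(dimethyl)silyl]oxy}-3-methylpent-2-enoate F8, with the minor Z isomer removed on silica. DIBAL-H (CH2Cl2, −78 °C) reduces F8 to 4.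

## Further compounds

F1 | step 5 | 7-{[(2E)-5-{[tert-butyl(dimethyl)silyl]oxy}-3-methylpent-2-en-1-yl]oxy}-8-methoxy-2H-chromen-2-one | CC(C)(C)[Si](C)(C)OCC/C(C)=C/COc1ccc2ccc(=O)oc2c1OC
F2 | step 5 | 7-{[(2E)-5-hydroxy-3-methylpent-2-en-1-yl]oxy}-8-methoxy-2H-chromen-2-one | OCC/C(C)=C/COc1ccc2ccc(=O)oc2c1OC
F3 | step 5 | (3E)-5-[(8-methoxy-2-oxo-2H-chromen-7-yl)oxy]-3-methylpent-3-enal | O=CC/C(C)=C/COc1ccc2ccc(=O)oc2c1OC
F4 | step 5 | methyl (4R,6E)-4-hydroxy-8-[(8-methoxy-2-oxo-2H-chromen-7-yl)oxy]-6-methyl-2-methylideneoct-6-enoate | C=C(C[C@@H](C/C(C)=C/COc1ccc2ccc(=O)oc2c1OC)O)C(=O)OC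
F5 | step 5 | 8-methoxy-7-{[(2E)-3-methyl-4-[(2R)-4-methylidene-5-oxooxolan-2-yl]but-2-en-1-yl]oxy}-2H-chromen-2-one | C=C1C[C@@H](C/C(C)=C/COc2ccc3ccc(=O)oc3c2OC)OC1=O
F6 | step 3 | [(2R,3R)-3-(2-{[tert-butyl(dimethyl)silyl]oxy}ethyl)-3-methyloxiran-2-yl]methyl 4-nitrobenzenesulfonate | CC(C)(C)[Si](C)(C)OCC[C@@]1(C)O[C@@H]1COS(=O)(=O)c1ccc(cc1)[N+](=O)[O-]
F7 | step 1 | 4-{[tert-butyl(dimethyl)silyl]oxy}butan-2-one | CC(=O)CCO[Si](C)(C)C(C)(C)C
F8 | step 1 | ethyl (2E)-5-{[tert-butyl(dimethyl)silyl]oxy}-3-methylpent-2-enoate | CCOC(=O)/C=C(\C)CCO[Si](C)(C)C(C)(C)C
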